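## Retrosynthetic overview

1. C2=C3 and the acid: Knoevenagel–Doebner condensation of a (2E,4E)-dienal with a C3 diacid (loss of CO2). C6=C7: cross-metathesis of a terminal vinyl group with a C6 dienal.
2. C13–O: copper-catalysed conjugate borylation/oxidation of an aryl enone. C15–aryl: aryllithium plus Weinreb enamide.
3. Key disconnection C11–C12 (sp3–sp3): nickel-catalysed, radical, stereoconvergent Negishi coupling of a chiral primary alkylzinc (C7–C11) with a racemic γ-chloro-α,β-unsaturated Weinreb amide (C12–C15). The ligand sets C12.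
4. C8–C9: anti-crotylboration of a chiral-pool β-bromo aldehyde (C9–C11, C10 bought). The racemic chloride comes from cross-metathesis of two small olefins.
5. Rings: none is formed. The benzene ring is carried in intact with the aryl bromide.

Assumption: the named antipodes of the pybox ligand (step 5), the Josiphos ligand (step 7) and the pinene-derived borane (step 2) follow the usual facial models; if a model run shows the opposite sense, the mirror-image ligand or reagent is used and nothing else changes.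

## Route

Step 1
Reactants: 1 (S)-3-bromo-2-methylpropan-1-ol
Product: 2 (S)-3-bromo-2-methylpropanal
Conditions: TEMPO (10 mol%), PhI(OAc)2 (1.1 equiv), CH2Cl2, 0 °C → rt; cold NaHCO3 wash; used at once as a solution
Reagents that add atoms: none
Why: TEMPO/oxoammonium oxidation stops at the aldehyde without base, so the α-stereocentre (C10, from the chiral pool) is not epimerised and HBr is not eliminated.

Step 2
Reactants: 2 (S)-3-bromo-2-methylpropanal; 3 trans-2-butene
Product: 6 (3R,4R,5S)-6-bromo-3,5-dimethylhex-1-en-4-ol, via crotylborane 4 (not isolated), via borinate ester 5 (not isolated)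
Conditions: 3 (excess), KOt-Bu, n-BuLi, THF, −78 → −45 °C; (+)-Ipc2BOMe, −78 °C; BF3·OEt2; then 2, −78 °C, 3 h; NaBO3·4H2O, THF/H2O, rt
Reagents that add atoms: none
Why: Brown crotylboration through a closed chair transition state: the E-crotyl unit gives 8,9-anti, and the reagent from (−)-α-pinene attacks the Re face, which is also the Felkin face of 2, giving 9,10-syn (matched double stereodifferentiation).

Step 3
Reactants: 6 (3R,4R,5S)-6-bromo-3,5-dimethylhex-1-en-4-ol
Product: 7 {[(3R,4R,5S)-6-bromo-3,5-dimethylhex-1-en-4-yl]oxy}triethylsilane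
Conditions: Et3SiOTf, 2,6-lutidine, CH2Cl2, −78 °C
Reagents that add atoms: triethylsilyl trifluoromethanesulfonate, CC[Si](CC)(CC)OS(=O)(=O)C(F)(F)F
Why: Silyl triflate silylation of a hindered secondary alcohol; the ether masks the OH for the organozinc step and later prevents oxa-Michael closure onto the enone.

Step 4
Reactants: 8 rac-3-chlorobut-1-ene; 9 N-methoxy-N-methylacrylamide
Product: 10 rac-(E)-4-chloro-N-methoxy-N-methylpent-2-enamide
Conditions: second-generation Hoveyda–Grubbs catalyst RuCl2(H2IMes)(=CH-C6H4-2-OiPr) (3 mol%), 8 (3 equiv), CH2Cl2, reflux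
Reagents that add atoms: none
Why: Olefin cross-metathesis of a terminal olefin with an acrylamide gives the E-enamide with loss of ethylene; the racemate is sufficient because the next step is stereoconvergent.

Step 5 (key step)
Reactants: 7 {[(3R,4R,5S)-6-bromo-3,5-dimethylhex-1-en-4-yl]oxy}triethylsilane; 10 rac-(E)-4-chloro-N-methoxy-N-methylpent-2-enamide
Product: 12 (2E,4R,6R,7S,8R)-N-methoxy-N,4,6,8-tetramethyl-7-[(triethylsilyl)oxy]deca-2,9-dienamide, via alkylzinc bromide 11 (not isolated)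
Conditions: 7, Zn dust, I2 (5 mol%), DMA, 70 °C; then 10 (1.5 equiv), NiCl2(dme) (5 mol%), 2,6-bis[(4S)-4-(2-phenylethyl)-4,5-dihydrooxazol-2-yl]pyridine (6.5 mol%), NaCl (4 equiv), DMA/DMF 1:1, −10 °C, 24 h
Reagents that add atoms: none
Why: Stereoconvergent nickel-catalysed Negishi coupling of a racemic secondary allylic chloride: halogen abstraction by the alkylnickel species turns both enantiomers of 10 into one planar, amide-conjugated allyl radical, which is captured by the chiral pybox–nickel alkyl and reductively eliminated at the carbon remote from the amide, so the C11–C12 bond forms in a radical reaction and the ligand alone sets 12R. The reaction class is known for γ-chloro-α,β-unsaturated carbonyl compounds, but this pairing (Weinreb amide, β-branched zinc reagent) is untested.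

Step 6
Reactants: 12 (2E,4R,6R,7S,8R)-N-methoxy-N,4,6,8-tetramethyl-7-[(triethylsilyl)oxy]deca-2,9-dienamide; 13 4-bromoaniline
Product: 17 (2E,4R,6R,7S,8R)-1-(4-aminophenyl)-4,6,8-trimethyl-7-[(triethylsilyl)oxy]deca-2,9-dien-1-one, via bis-silyl bromoaniline 14 (not isolated), via aryllithium 15 (not isolated), via bis-silyl enone 16 (not isolated)
Conditions: 13 (1.5 equiv), n-BuLi then Me3SiCl (1 equiv each, twice), THF, −78 → 0 °C; t-BuLi (2 equiv), −78 °C; add 12, −78 °C, 1 h; aq. citric acid, 0 °C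
Reagents that add atoms: none
Why: Weinreb ketone synthesis: the aryllithium from bromine–lithium exchange on the N,N-disilylated bromoaniline adds 1,2 to the enamide to give a stable chelate that releases the enone on work-up, where the N–Si bonds are also hydrolysed.

Step 7
Reactants: 17 (2E,4R,6R,7S,8R)-1-(4-aminophenyl)-4,6,8-trimethyl-7-[(triethylsilyl)oxy]deca-2,9-dien-1-one
Product: 20 (3R,4R,6R,7S,8R)-1-(4-aminophenyl)-3,7-dihydroxy-4,6,8-trimethyldec-9-en-1-one, via boryl ketone 18 (not isolated), via silyl ether 19 (not isolated)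
Conditions: CuCl (5 mol%), NaOt-Bu (7 mol%), (S)-1-[(R)-2-(diphenylphosphino)ferrocenyl]ethyldicyclohexylphosphine ((S,R)-Josiphos, 6 mol%), B2pin2 (1.2 equiv), MeOH (2 equiv), THF, rt; NaBO3·4H2O, THF/H2O, rt; then 1 M HCl, rt
Reagents that add atoms: sodium perborate (used as the tetrahydrate), [Na+].[O-]OB=O
Why: Copper-catalysed conjugate borylation followed by stereoretentive perborate oxidation: the chiral bisphosphine–copper boryl adds anti to the C11 chain in the allylic-strain-minimised conformer (substrate and catalyst matched) to give 13R, 12,13-syn; dilute acid then cleaves the triethylsilyl ether.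

Step 8
Reactants: 20 (3R,4R,6R,7S,8R)-1-(4-aminophenyl)-3,7-dihydroxy-4,6,8-trimethyldec-9-en-1-one; 21 (2E,4E)-hexa-2,4-dienal
Product: 22 (2E,4E,6R,7S,8R,10R,11R)-13-(4-aminophenyl)-7,11-dihydroxy-6,8,10-trimethyl-13-oxotrideca-2,4-dienal
Conditions: second-generation Hoveyda–Grubbs catalyst RuCl2(H2IMes)(=CH-C6H4-2-OiPr) (10 mol%, two portions), 21 (5 equiv), 1,4-benzoquinone (20 mol%), CH2Cl2, 40 °C
Reagents that add atoms: none
Why: Olefin cross-metathesis: the ruthenium alkylidene engages the more electron-rich distal (4,5) olefin of the dienal rather than the formyl-conjugated one, giving the E C6=C7 bond with loss of propene; benzoquinone suppresses olefin migration at allylic C8.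

Step 9
Reactants: 22 (2E,4E,6R,7S,8R,10R,11R)-13-(4-aminophenyl)-7,11-dihydroxy-6,8,10-trimethyl-13-oxotrideca-2,4-dienal; 23 malonic acid
Product: 25 mohangic acid F, via alkylidenemalonic acid 24 (not isolated)
Conditions: 23 (3 equiv), pyridine, piperidine (0.2 equiv), 60 °C; acidify to pH 4
Reagents that add atoms: none
Why: Knoevenagel–Doebner condensation: amine-catalysed condensation with malonic acid and pyridine-promoted decarboxylation give the E-2,3 double bond and the free acid directly, in a buffered medium that should spare the β-hydroxy ketone.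

## Compound list

1 | (S)-3-bromo-2-methylpropan-1-ol | OC[C@H](C)CBr | starting material
2 | (S)-3-bromo-2-methylpropanal | O=C[C@H](C)CBr | intermediate
3 | trans-2-butene | C/C=C/C | starting material
4 | (E)-but-2-en-1-yl-bis(isopinocampheyl)borane, isopinocampheyl groups from (−)-α-pinene | C/C=C/CB([C@H]1C[C@H]2C[C@@H]([C@@H]1C)C2(C)C)[C@H]1C[C@H]2C[C@@H]([C@@H]1C)C2(C)C | intermediate
5 | (3R,4R,5S)-6-bromo-3,5-dimethylhex-1-en-4-yl bis(isopinocampheyl)borinate | C[C@H](C=C)[C@@H](OB([C@H]1C[C@H]2C[C@@H]([C@@H]1C)C2(C)C)[C@H]1C[C@H]2C[C@@H]([C@@H]1C)C2(C)C)[C@H](C)CBr | intermediate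
6 | (3R,4R,5S)-6-bromo-3,5-dimethylhex-1-en-4-ol | C[C@H](C=C)[C@@H](O)[C@H](C)CBr | intermediate
7 | {[(3R,4R,5S)-6-bromo-3,5-dimethylhex-1-en-4-yl]oxy}triethylsilane | C[C@H](C=C)[C@@H](O[Si](CC)(CC)CC)[C@H](C)CBr | intermediate
8 | rac-3-chlorobut-1-ene | CC(Cl)C=C | starting material
9 | N-methoxy-N-methylacrylamide | C=CC(=O)N(C)OC | starting material
10 | rac-(E)-4-chloro-N-methoxy-N-methylpent-2-enamide | CC(Cl)/C=C/C(=O)N(C)OC | intermediate
11 | bromo{(2S,3R,4R)-2,4-dimethyl-3-[(triethylsilyl)oxy]hex-5-en-1-yl}zinc | C[C@H](C=C)[C@@H](O[Si](CC)(CC)CC)[C@H](C)C[Zn]Br | intermediate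
12 | (2E,4R,6R,7S,8R)-N-methoxy-N,4,6,8-tetramethyl-7-[(triethylsilyl)oxy]deca-2,9-dienamide | C[C@H](C=C)[C@@H](O[Si](CC)(CC)CC)[C@H](C)C[C@@H](C)/C=C/C(=O)N(C)OC | intermediate
13 | 4-bromoaniline | Nc1ccc(Br)cc1 | starting material
14 | 4-bromo-N,N-bis(trimethylsilyl)aniline | C[Si](C)(C)N(c1ccc(Br)cc1)[Si](C)(C)C | intermediate
15 | {4-[bis(trimethylsilyl)amino]phenyl}lithium | [Li]c1ccc(cc1)N([Si](C)(C)C)[Si](C)(C)C | intermediate
16 | (2E,4R,6R,7S,8R)-1-{4-[bis(trimethylsilyl)amino]phenyl}-4,6,8-trimethyl-7-[(triethylsilyl)oxy]deca-2,9-dien-1-one | C[C@H](C=C)[C@@H](O[Si](CC)(CC)CC)[C@H](C)C[C@@H](C)/C=C/C(=O)c1ccc(cc1)N([Si](C)(C)C)[Si](C)(C)C | intermediate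
17 | (2E,4R,6R,7S,8R)-1-(4-aminophenyl)-4,6,8-trimethyl-7-[(triethylsilyl)oxy]deca-2,9-dien-1-one | C[C@H](C=C)[C@@H](O[Si](CC)(CC)CC)[C@H](C)C[C@@H](C)/C=C/C(=O)c1ccc(N)cc1 | intermediate
18 | (3R,4R,6R,7S,8R)-1-(4-aminophenyl)-4,6,8-trimethyl-3-(4,4,5,5-tetramethyl-1,3,2-dioxaborolan-2-yl)-7-[(triethylsilyl)oxy]dec-9-en-1-one | C[C@H](C=C)[C@@H](O[Si](CC)(CC)CC)[C@H](C)C[C@@H](C)[C@H](B1OC(C)(C)C(C)(C)O1)CC(=O)c1ccc(N)cc1 | intermediate
19 | (3R,4R,6R,7S,8R)-1-(4-aminophenyl)-3-hydroxy-4,6,8-trimethyl-7-[(triethylsilyl)oxy]dec-9-en-1-one | C[C@H](C=C)[C@@H](O[Si](CC)(CC)CC)[C@H](C)C[C@@H](C)[C@H](O)CC(=O)c1ccc(N)cc1 | intermediate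
20 | (3R,4R,6R,7S,8R)-1-(4-aminophenyl)-3,7-dihydroxy-4,6,8-trimethyldec-9-en-1-one | C[C@H](C=C)[C@@H](O)[C@H](C)C[C@@H](C)[C@H](O)CC(=O)c1ccc(N)cc1 | intermediate
21 | (2E,4E)-hexa-2,4-dienal | C/C=C/C=C/C=O | starting material
22 | (2E,4E,6R,7S,8R,10R,11R)-13-(4-aminophenyl)-7,11-dihydroxy-6,8,10-trimethyl-13-oxotrideca-2,4-dienal | C[C@H](/C=C/C=C/C=O)[C@@H](O)[C@H](C)C[C@@H](C)[C@H](O)CC(=O)c1ccc(N)cc1 | intermediate
23 | malonic acid | OC(=O)CC(=O)O | starting material
24 | 2-[(2E,4E,6R,7S,8R,10R,11R)-13-(4-aminophenyl)-7,11-dihydroxy-6,8,10-trimethyl-13-oxotrideca-2,4-dien-1-ylidene]propanedioic acid | C[C@H](/C=C/C=C/C=C(C(=O)O)C(=O)O)[C@@H](O)[C@H](C)C[C@@H](C)[C@H](O)CC(=O)c1ccc(N)cc1 | intermediate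
25 | mohangic acid F, (2E,4E,6E,8R,9S,10R,12R,13R)-15-(4-aminophenyl)-9,13-dihydroxy-8,10,12-trimethyl-15-oxopentadeca-2,4,6-trienoic acid | C[C@H](/C=C/C=C/C=C/C(=O)O)[C@@H](O)[C@H](C)C[C@@H](C)[C@H](O)CC(=O)c1ccc(N)cc1 | target

## Step count and risk

Total step count: 9. Longest linear sequence: 8 steps (1 → 2 → 6 → 7 → 12 → 17 → 20 → 22 → 25).

The three steps most likely to fail:

**Step 5.** The β-branched zinc reagent may transmetallate slowly, and the amide-substituted allyl radical may couple with poor regio- or enantiocontrol. The fallback sets out from 11 and comes back at 12. The same zinc reagent 11 is coupled, still under radical stereoconvergent nickel/pybox conditions (NiCl2(dme), the i-Pr-pybox antipode that gives 12R, 1,3-dimethyl-2-imidazolidinone/THF, 0 °C), with a better-precedented electrophile class. That electrophile is the racemic α-bromo amide rac-N-benzyl-2-bromo-N-phenylpropanamide F1, made from 2-bromopropanoyl bromide and N-benzylaniline. The coupling gives (2R,4R,5S,6R)-N-benzyl-2,4,6-trimethyl-N-phenyl-5-[(triethylsilyl)oxy]oct-7-enamide F2, with C12 now set α to the carbonyl. LiAlH4 at −78 °C stops at the aldehyde for this anilide and gives (2R,4R,5S,6R)-2,4,6-trimethyl-5-[(triethylsilyl)oxy]oct-7-enal F3. Wittig olefination with Ph3P=CHC(O)N(OMe)Me (CH2Cl2, rt) then gives 12. If the failure lies in making 11 itself, the reductive-lithiation entry described next delivers 11 without zinc insertion.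

**Step 1.** β-Bromo aldehyde 2 may lose HBr or epimerise before it is crotylated. The fallback sets out from 1 and comes back at 11. PhSNa (EtOH, rt) displaces the bromide of 1 to give (S)-2-methyl-3-(phenylsulfanyl)propan-1-ol F4. Parikh–Doering oxidation gives (S)-2-methyl-3-(phenylsulfanyl)propanal F5, whose thiolate is a far poorer leaving group. The same crotylboration, with an ethanolamine work-up to spare the sulfide, gives (3R,4R,5S)-3,5-dimethyl-6-(phenylsulfanyl)hex-1-en-4-ol F6, which Et3SiOTf converts into triethyl{[(3R,4R,5S)-3,5-dimethyl-6-(phenylsulfanyl)hex-1-en-4-yl]oxy}silane F7. Reductive lithiation with lithium 4,4′-di-tert-butylbiphenylide (THF, −78 °C) gives {(2R,3S,4R)-2,4-dimethyl-3-[(triethylsilyl)oxy]hex-5-en-1-yl}lithium F8, which ZnBr2 traps at once to give 11 for the coupling. This entry also avoids the 5-exo radical cyclisation that can compete during zinc insertion into 7.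

**Step 8.** The dienal has two olefins that can enter metathesis, and the following Doebner step heats an unprotected β-hydroxy ketone. The fallback sets out from 20 and comes back at 25. Cross-metathesis of 20 with crotonaldehyde (same ruthenium catalyst), a partner with a single reactive olefin, gives (2E,4R,5S,6R,8R,9R)-11-(4-aminophenyl)-5,9-dihydroxy-4,6,8-trimethyl-11-oxoundec-2-enal F9. After transient silylation of OH and NH2 with N,O-bis(trimethylsilyl)acetamide, Horner–Wadsworth–Emmons reaction with lithiated triethyl 4-phosphonocrotonate (LiN(SiMe3)2, THF, −78 → 0 °C; citric acid work-up) gives ethyl (2E,4E,6E,8R,9S,10R,12R,13R)-15-(4-aminophenyl)-9,13-dihydroxy-8,10,12-trimethyl-15-oxopentadeca-2,4,6-trienoate F10. Me3SnOH (1,2-dichloroethane, 60 °C) cleaves the ester to 25. This replaces steps 8 and 9 with three steps.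

## Further compounds

F1 | step 5 | rac-N-benzyl-2-bromo-N-phenylpropanamide | CC(Br)C(=O)N(Cc1ccccc1)c1ccccc1
F2 | step 5 | (2R,4R,5S,6R)-N-benzyl-2,4,6-trimethyl-N-phenyl-5-[(triethylsilyl)oxy]oct-7-enamide | C[C@H](C=C)[C@@H](O[Si](CC)(CC)CC)[C@H](C)C[C@@H](C)C(=O)N(Cc1ccccc1)c1ccccc1
F3 | step 5 | (2R,4R,5S,6R)-2,4,6-trimethyl-5-[(triethylsilyl)oxy]oct-7-enal | C[C@H](C=C)[C@@H](O[Si](CC)(CC)CC)[C@H](C)C[C@@H](C)C=O
F4 | step 1 | (S)-2-methyl-3-(phenylsulfanyl)propan-1-ol | OC[C@H](C)CSc1ccccc1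
F5 | step 1 | (S)-2-methyl-3-(phenylsulfanyl)propanal | O=C[C@H](C)CSc1ccccc1
F6 | step 1 | (3R,4R,5S)-3,5-dimethyl-6-(phenylsulfanyl)hex-1-en-4-ol | C[C@H](C=C)[C@@H](O)[C@H](C)CSc1ccccc1
F7 | step 1 | triethyl{[(3R,4R,5S)-3,5-dimethyl-6-(phenylsulfanyl)hex-1-en-4-yl]oxy}silane | C[C@H](C=C)[C@@H](O[Si](CC)(CC)CC)[C@H](C)CSc1ccccc1
F8 | step 1 | {(2R,3S,4R)-2,4-dimethyl-3-[(triethylsilyl)oxy]hex-5-en-1-yl}lithium | C[C@H](C=C)[C@@H](O[Si](CC)(CC)CC)[C@H](C)C[Li]
F9 | step 8 | (2E,4R,5S,6R,8R,9R)-11-(4-aminophenyl)-5,9-dihydroxy-4,6,8-trimethyl-11-oxoundec-2-enal | C[C@H](/C=C/C=O)[C@@H](O)[C@H](C)C[C@@H](C)[C@H](O)CC(=O)c1ccc(N)cc1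
F10 | step 8 | ethyl (2E,4E,6E,8R,9S,10R,12R,13R)-15-(4-aminophenyl)-9,13-dihydroxy-8,10,12-trimethyl-15-oxopentadeca-2,4,6-trienoate | C[C@H](/C=C/C=C/C=C/C(=O)OCC)[C@@H](O)[C@H](C)C[C@@H](C)[C@H](O)CC(=O)c1ccc(N)cc1
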